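- I took the easy step first, adding the three columns of each reading below and treating the shortfall from the whole charge as right-handed product, the one column not measured.

the same everywhere: left-handed substrate 0.50 M; right-handed substrate 0.50 M; gas 52 mM (held)
- Thursday's: racemization catalyst 7.5 mM; run made earlier
- Friday's: racemization catalyst 11 mM; run made earlier
- flask: racemization catalyst 15 mM; time 80 min

- Thursday's (time / min: left-handed substrate / %, right-handed substrate / %, left-handed product / %): 15.0: 38.4, 42.0, 19.5; 30.0: 31.8, 32.4, 33.8; 40.0: 27.4, 28.6, 43.6; 60.0: 19.8, 21.3, 57.7; 80.0: 14.6, 14.8, 66.9; 90.0: 13.4, 13.5, 72.0
- Friday's (time / min: left-handed substrate / %, right-handed substrate / %, left-handed product / %): 15.0: 39.4, 40.4, 19.6; 30.0: 31.3, 33.1, 33.8; 40.0: 26.9, 27.5, 43.7; 60.0: 20.2, 20.7, 58.2; 80.0: 15.2, 16.5, 68.8; 90.0: 12.6, 12.6, 74.3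

(standard deviation of a reading: 0.5 percentage points)

- reagent is single-handed; left-handed substrate and right-handed substrate are mirror images of each other, charged as a racemate, each of them at the stated concentration
- at the start none of reagent is dissolved
- candidate steps: reagent <-> dormant form; left-handed substrate + racemization catalyst <-> right-handed substrate + racemization catalyst; reagent + right-handed substrate -> right-handed product; reagent + left-handed substrate -> left-handed product; gas <-> reagent
- an excess is below zero if the other one leads
- the handed part of reagent does not stay in what it makes, so the products of the two hands are mirror images too

1. part of the left-handed substrate and right-handed substrate charged together that has reacted at 80 min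
2. excess of left-handed product over right-handed product in the product at 80 min
3. excess of right-handed substrate over left-handed substrate among what is left of the two at 80 min

- Two rates matter, $r_L$ for making left-handed product and $r_R$ for making right-handed product: reagent multiplies both and cancels from $r_R/r_L$, and the substrates cancel while the two hands stay equal.
- Thursday's run had the lowest catalyst charge, yet its substrates read 38.4% and 42.0% at 15.0 min, a gap smaller than the 19.5% of left-handed product, and 13.4% and 13.5% at 90.0 min, a gap smaller than the 72.0% of left-handed product.
- So time dropped out, and I summed the shortfall over both runs and divided by the summed left-handed product, reading $q$ = 2.31%, the right-handed product made per left-handed product, which is the inverse of the selectivity factor.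
- One minus $q$ over one plus $q$ gave me an estimated excess of left-handed product of 95.5% for the flask.
- The forecast, reasoning that “The missing balance is the right-handed product”, gave 69.5% reacted, a product excess of 96% and a substrate excess of 1.3%.
- The flask gave 70.0% reacted, a product excess of 95.7% and a substrate excess of 0.604%, and each of the forecast's numbers stood within its tolerance.

    reagent ⇌ dormant form (K = 24.0, k = 0.00477 min⁻¹)
    left-handed substrate + racemization catalyst ⇌ right-handed substrate + racemization catalyst, rate k2*[racemization catalyst]*[left-handed substrate] forward; the back reaction follows from the equilibrium constant (k = 81.0 L mol⁻¹ min⁻¹)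
    reagent + right-handed substrate → right-handed product (k = 0.0126 L mol⁻¹ min⁻¹)
    reagent + left-handed substrate → left-handed product (k = 0.584 L mol⁻¹ min⁻¹)
    gas ⇌ reagent, rate k5*(csat - [reagent]) (kL = 7.64 min⁻¹)

- In the flask at 80.0 min the step to left-handed product used left-handed substrate at 0.025 of the forward racemization rate. For the neighbouring flask with 0.037 M of catalyst I took the same $q$ of 2.31% and so the same estimate of 95.5%; that flask gave a product excess of 95.8%, with 70.1% reacted and a substrate excess of 0.245%.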